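The route rests on cutting the ten-membered ring at C3–C4 and C9–C10, which leaves C4–C9 as one block. This block, with the ring-cis tetrasubstituted chloroalkene C5(Me)=C6(Cl), the oxygen-bearing C7 and C8, and the termini C4 and C9, is the carbon ring of a chlorotoluene. A Rieske dioxygenase cis-dihydroxylates commercial 2-chloro-5-iodotoluene (1) at the only unsubstituted edge: C7–O and C8–O form enantioselectively and aromaticity is broken in one operation, while the ring fixes the alkene geometry. The precursor is the bought arene; its iodine at C9 steers the enzyme and is then removed. Ring A is later built on C9 by a butenolide Diels–Alder reaction and the lactone is annulated last.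

Key step: step 1

Assumption: locants follow the briarane numbering of the target (C1 quaternary fusion carbon, C2–C10 round the ten-membered ring, C11–C14 in ring A, C15 methyl on C1, C17–C19 lactone, C20 methyl on C11); the SMILES in the compound list define all configurations.
Remark: of the two centres made in step 1 only C7 reaches the target; C8 is a relay centre that is epimerised in step 6 and becomes a ketone in step 24.

Step 1
Reactants: 1 2-chloro-5-iodotoluene
Product: 2 (1S,2R)-3-chloro-6-iodo-4-methylcyclohexa-3,5-diene-1,2-diol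
Conditions: whole cells of recombinant E. coli expressing a toluene dioxygenase (todC1C2BA, wild type or a variant chosen by screening), air, glucose, phosphate buffer pH 7.2, 30 °C
Reagents that add atoms: dioxygen, O=O
Why: Rieske arene cis-dihydroxylation: electrons pass from NADH through the [2Fe–2S] cluster to the mononuclear non-heme iron site, where O2 is activated and both oxygen atoms are delivered to the same face of one arene edge, giving the cis-dihydrodiol and breaking aromaticity. The closest known reactions are the toluene- and chlorobenzene-dioxygenase oxidations of para-dihalobenzenes, 4-substituted iodobenzenes and halotoluenes. No ring is closed. C7 and C8 are set together by the enzyme pocket: the larger iodine should anchor the substrate, so the sense of induction is that of an iodobenzene (C8 S, C7 R), opposite to chlorine-directed binding. Regioselectivity is secured by the substrate, because C7–C8 is the only edge that carries two hydrogens; selectivity against hydroxylation of the benzylic methyl group must come from the choice of enzyme. The diol is protected at once because it can dehydrate to a phenol.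

Step 2
Reactants: 2 (1S,2R)-3-chloro-6-iodo-4-methylcyclohexa-3,5-diene-1,2-diol
Product: 3 (3aR,7aS)-4-chloro-7-iodo-2,2,5-trimethyl-3a,7a-dihydro-1,3-benzodioxole
Conditions: 2,2-dimethoxypropane, TsOH·H2O (cat.), acetone, 0 °C
Reagents that add atoms: 2,2-dimethoxypropane, COC(C)(C)OC
Why: Acid-catalysed acetonide formation (transacetalisation) on the cis-diol should be fast and blocks dehydration to a phenol; no stereocentre changes.

Step 3
Reactants: 3 (3aR,7aS)-4-chloro-7-iodo-2,2,5-trimethyl-3a,7a-dihydro-1,3-benzodioxole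
Product: 4 (3aR,7aR)-4-chloro-2,2,5-trimethyl-3a,7a-dihydro-1,3-benzodioxole
Conditions: Pd(PPh3)4 (cat.), Bu3SnH, THF, 20 °C
Reagents that add atoms: none
Why: Palladium-catalysed hydrodehalogenation: zerovalent palladium inserts into the vinylic C–I bond far faster than into C–Cl and Bu3SnH then delivers hydride, so only iodine should be replaced; 4 is used at once because such dienes dimerise.

Step 4
Reactants: 4 (3aR,7aR)-4-chloro-2,2,5-trimethyl-3a,7a-dihydro-1,3-benzodioxole
Product: 6 (E)-chloroalkene diol with primary alcohols at C4 and C9 on the cis-7,8-acetonide, via ozonide 5 (not isolated)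
Conditions: O3, CH2Cl2, −78 °C (Sudan Red 7B end point); then NaBH4, MeOH, −78 → 0 °C
Reagents that add atoms: ozone, [O-][O+]=O
Why: Ozonolysis with reductive work-up: ozone should attack the electron-richer cis-disubstituted C4=C9 bond before the chlorine-bearing tetrasubstituted C5=C6 bond, and NaBH4 reduces the ozonide to the two primary alcohols without touching C7, C8 or the ring-derived E alkene.

Step 5
Reactants: 6 (E)-chloroalkene diol with primary alcohols at C4 and C9
Product: 7 C4 allylic chloride with free C9 alcohol on the cis-7,8-acetonide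
Conditions: N-chlorosuccinimide, Me2S, CH2Cl2, −25 → 0 °C, base-free work-up
Reagents that add atoms: N-chlorosuccinimide, O=C1CCC(=O)N1Cl
Why: Corey–Kim chlorination: the chlorodimethylsulfonium reagent turns the allylic alkoxysulfonium salt into the chloride by SN2 collapse, while the saturated C9 alcohol is returned unchanged when no amine is added.

Step 6
Reactants: 7 C4 allylic chloride with free C9 alcohol
Product: 9 trans-dioxolane C9 aldehyde (C8 epimerised), via cis-aldehyde 8 (not isolated)
Conditions: SO3·pyridine, DMSO, i-Pr2NEt, CH2Cl2, 0 °C; then excess i-Pr2NEt, 20 °C until equilibrated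
Reagents that add atoms: none
Why: Parikh–Doering oxidation followed by base-mediated epimerisation: the C8 hydrogen of 8 is acidic and equilibration through the enol should favour the trans-disubstituted dioxolane, while β-elimination is disfavoured because the C7–O bond is held in the ring near the nodal plane of the enolate; turning the relay centre C8 makes the Felkin product of step 7 the one with the target configuration at C9.

Step 7
Reactants: 9 trans-dioxolane C9 aldehyde
Product: 10 C9 allylic alcohol (C9 S; 8,9-anti) carrying the C10 vinyl group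
Conditions: vinylmagnesium bromide, THF, −78 °C, cold quench
Reagents that add atoms: vinylmagnesium bromide, C=C[Mg]Br
Why: Grignard addition under Felkin–Anh control: with the C8–O bond anti to the incoming vinyl group the nucleophile passes the C8 hydrogen and should give the 8,9-anti alcohol, which is C9 S as in the target; the minor epimer is removed by chromatography and the allylic chloride is inert at this temperature.

Step 8
Reactants: 10 C9 allylic alcohol
Product: 11 C9 acetoacetate ester
Conditions: diketene, DMAP (cat.), CH2Cl2, 0 °C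
Reagents that add atoms: diketene (4-methylideneoxetan-2-one), C=C1CC(=O)O1
Why: DMAP-catalysed acylation with diketene gives the acetoacetate under mild conditions and brings in C15, C1, C2 and C3 without touching a stereocentre.

Step 9
Reactants: 11 C9 acetoacetate ester
Product: 14 3-acetyl-5-substituted furan-2(5H)-one (butenolide C9–O–C15(=O)–C1=C10 with the acetyl group on C1), via ozonide 12 (not isolated), via aldehyde 13 (not isolated)
Conditions: O3, CH2Cl2, −78 °C (Sudan Red 7B end point); Me2S, −78 → 0 °C; then piperidinium acetate (cat.), −20 °C, short contact, neutral silica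
Reagents that add atoms: none
Why: Ozonolysis of the terminal vinyl group (far more electron-rich than the deactivated chloroalkene) followed by intramolecular Knoevenagel condensation of the acetoacetate methylene onto the new C10 aldehyde closes the five-membered ring and dehydrates to the doubly activated butenolide; cold, brief catalysis is chosen to keep C9 from epimerising.

Step 10
Reactants: 15 (E)-4-methoxybut-3-en-2-one
Product: 16 (E)-1-methoxypent-1-en-3-one
Conditions: LiN(i-Pr)2, THF, −78 °C; iodomethane, −78 → −20 °C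
Reagents that add atoms: iodomethane, CI
Why: Kinetic enolate alkylation: the methyl group of the vinylogous ester is the only enolisable site and its lithium enolate is methylated to the ethyl ketone.

Step 11
Reactants: 16 (E)-1-methoxypent-1-en-3-one
Product: 17 (1E,3Z)-3-(tert-butyldimethylsilyloxy)-1-methoxypenta-1,3-diene
Conditions: tert-butyldimethylsilyl trifluoromethanesulfonate, Et3N, Et2O, 0 °C
Reagents that add atoms: tert-butyldimethylsilyl trifluoromethanesulfonate, CC(C)(C)[Si](C)(C)OS(=O)(=O)C(F)(F)F
Why: Soft enolisation with a silyl triflate and an amine gives the 2-silyloxydiene; the Z enol ether (methyl trans to the vinyl group) is the favoured isomer and the one that can reach the s-cis conformation.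

Step 12
Reactants: 14 3-acetyl-5-substituted furan-2(5H)-one; 17 (1E,3Z)-3-(tert-butyldimethylsilyloxy)-1-methoxypenta-1,3-diene
Product: 18 cis-fused cycloadduct (ring A as C12 silyl enol ether with C14 methoxy group; C1 quaternary with C15 lactone carbonyl and C2 acetyl)
Conditions: toluene, 0 → 25 °C, excess 17, no acid or base
Reagents that add atoms: none
Why: Normal-demand Diels–Alder reaction of a Danishefsky-type diene: both acceptors sit on C1 so the nucleophilic terminus C11 bonds to C10, the diene adds to the butenolide face anti to the C9 substituent (fixing C1 and C10 relative to C9), and the endo mode with respect to the ring carbonyl places the outside methyl on C11 cis to C9 and C15, which is the all-cis C1/C10/C11 pattern of the target.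

Step 13
Reactants: 18 cis-fused cycloadduct
Product: 19 macrocyclic keto lactone (ten-membered ring closed at C3–C4; lactone bridge C1–C15(=O)–O–C9)
Conditions: KN(SiMe3)2, 18-crown-6, THF, −78 → 0 °C, high dilution (slow addition of 18)
Reagents that add atoms: none
Why: Intramolecular C-alkylation of a ketone enolate by a primary allylic chloride: C3 is the only enolisable position, and the cis-fused lactone holds the C2 acetyl group and C8 on the same face, so the two chain ends are within reach for ten-membered ring closure.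

Step 14
Reactants: 19 macrocyclic keto lactone
Product: 20 C2 alcohol (2S)
Conditions: Zn(BH4)2, Et2O, −30 °C
Reagents that add atoms: none
Why: Chelation-controlled ketone reduction: zinc bridges the C2 ketone and the lactone carbonyl on C1, and hydride then enters from the exposed face on the C14 side, away from the ring chain that runs to C9, which should give the 2S alcohol.

Step 15
Reactants: 20 C2 alcohol
Product: 21 lactol (C15 at the aldehyde level; anomers)
Conditions: i-Bu2AlH (2.5 equiv), CH2Cl2, −78 °C
Reagents that add atoms: none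
Why: Partial reduction of a γ-lactone with i-Bu2AlH at low temperature stops at the tetrahedral aluminium hemiacetal, which gives the lactol on work-up; the C2 alkoxide consumes one equivalent.

Step 16
Reactants: 21 lactol
Product: 22 C2 acetate with acetylated lactol
Conditions: Ac2O, pyridine, DMAP (cat.), CH2Cl2, 25 °C
Reagents that add atoms: acetic anhydride, CC(=O)OC(C)=O
Why: DMAP-catalysed acetylation esterifies the hindered C2 alcohol and the lactol hydroxyl, so the C2 acetate of the target is in place while O9 is still tied up.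

Step 17
Reactants: 22 C2 acetate with acetylated lactol
Product: 24 C15 methyl compound with free C9 hydroxyl, via tosylhydrazone 23 (not isolated)
Conditions: TsNHNH2, pyridinium acetate (cat.), EtOH, 50 °C; then catecholborane, CHCl3, 0 °C; then NaOAc·3H2O, 60 °C
Reagents that add atoms: none
Why: Caglioti-type deoxygenation in the Kabalka variant: the lactol acetate exchanges with tosylhydrazide to the open-chain hydrazone, catecholborane adds hydride to C=N, and acetate-induced loss of sulfinate and dinitrogen leaves the C15 methyl group and frees the C9 hydroxyl; the C2 ester and the silyl enol ether should survive.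

Step 18
Reactants: 24 C15 methyl compound with free C9 hydroxyl
Product: 25 C9 tert-butyldimethylsilyl ether
Conditions: tert-butyldimethylsilyl trifluoromethanesulfonate, 2,6-lutidine, CH2Cl2, −78 → 0 °C
Reagents that add atoms: tert-butyldimethylsilyl trifluoromethanesulfonate, CC(C)(C)[Si](C)(C)OS(=O)(=O)C(F)(F)F
Why: Silylation with a silyl triflate and a hindered pyridine protects the hindered secondary C9 alcohol for the end game.

Step 19
Reactants: 25 C9 tert-butyldimethylsilyl ether
Product: 27 ring A enone (C12 ketone with C13=C14), via methoxy ketone 26 (not isolated)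
Conditions: CF3CO2H (2 equiv), CH2Cl2, 0 °C, short contact
Reagents that add atoms: none
Why: Acid hydrolysis of the silyl enol ether gives the β-methoxy ketone, which loses methanol by acid-catalysed β-elimination to the enone (the usual unveiling of a Danishefsky-type adduct); brief contact at 0 °C is meant to spare the acetonide, the C9 silyl ether and the C11 centre.

Step 20
Reactants: 27 ring A enone
Product: 28 12β-allylic alcohol
Conditions: NaBH4, CeCl3·7H2O, MeOH, −78 °C
Reagents that add atoms: none
Why: Luche reduction (1,2-selective): hydride should enter C12 from the α face, anti to the neighbouring β-methyl group on C11, giving the 12β-alcohol.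

Step 21
Reactants: 28 12β-allylic alcohol
Product: 29 12α-acetate (C12 R)
Conditions: PPh3, i-PrO2CN=NCO2i-Pr, AcOH, toluene, 0 → 25 °C
Reagents that add atoms: acetic acid, CC(=O)O
Why: Mitsunobu reaction: the activated allylic C12 oxygen is displaced by acetate with inversion from the open α face, which sets the acetate trans to the C11 methyl group; SN2′ attack at C14 is blocked by the quaternary C1.

Step 22
Reactants: 29 12α-acetate
Product: 30 C7/C8 diol
Conditions: AcOH/H2O/THF, 40 °C
Reagents that add atoms: none
Why: Acid-catalysed hydrolysis of the acetonide frees the two hydroxyls; the hindered secondary silyl ether and the acetates should survive aqueous acetic acid.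

Step 23
Reactants: 30 C7/C8 diol
Product: 31 O7 2-bromopropanoate (both bromide epimers) with free C8 hydroxyl
Conditions: 2-bromopropanoyl bromide (1.05 equiv), 2,4,6-collidine, CH2Cl2, −78 → −40 °C
Reagents that add atoms: 2-bromopropanoyl bromide, CC(Br)C(Br)=O
Why: Regioselective O-acylation: the allylic C7 hydroxyl next to a flat sp2 carbon should react faster than the C8 hydroxyl, which lies between two oxygenated sp3 carbons beside the bulky C9 silyl ether; the two bromide epimers converge in step 25.

Step 24
Reactants: 31 O7 2-bromopropanoate with free C8 hydroxyl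
Product: 32 C8 ketone
Conditions: Dess–Martin periodinane, NaHCO3, CH2Cl2, 0 °C; used at once
Reagents that add atoms: none
Why: Dess–Martin oxidation under buffered, neutral conditions converts the remaining secondary alcohol into the ketone without epimerising C7 or C9.

Step 25
Reactants: 32 C8 ketone
Product: 33 9-O-silyl ether of the target (γ-lactone closed; C8 tertiary alcohol)
Conditions: SmI2 (2.5 equiv), THF, −78 °C, slow addition of 32
Reagents that add atoms: none
Why: Samarium-mediated intramolecular Reformatsky reaction: SmI2 reduces the C–Br bond faster than the ketone, and the samarium enolate adds to the neighbouring C8 carbonyl within a chelate to close the γ-lactone; peripheral attack should place the C8 hydroxyl cis to C6 across the new ring (C8 S) and the C17 methyl group anti to C9 (C17 R).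

Step 26
Reactants: 33 9-O-silyl ether of the target
Product: 34 CNP0296164.1
Conditions: HF·pyridine, pyridine/THF, 0 → 25 °C
Reagents that add atoms: none
Why: Fluoride-mediated desilylation under acidic, non-basic conditions removes the C9 silyl ether without acetyl migration or retro-aldol opening of the β-hydroxy lactone.

Compound list
1 | 2-chloro-5-iodotoluene | Cc1cc(I)ccc1Cl | starting material
2 | (1S,2R)-3-chloro-6-iodo-4-methylcyclohexa-3,5-diene-1,2-diol | CC1=C(Cl)[C@H](O)[C@H](O)C(I)=C1 | intermediate
3 | (3aR,7aS)-4-chloro-7-iodo-2,2,5-trimethyl-3a,7a-dihydro-1,3-benzodioxole | CC1=C(Cl)[C@@H]2OC(C)(C)O[C@@H]2C(I)=C1 | intermediate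
4 | (3aR,7aR)-4-chloro-2,2,5-trimethyl-3a,7a-dihydro-1,3-benzodioxole | CC1=C(Cl)[C@@H]2OC(C)(C)O[C@@H]2C=C1 | intermediate
5 | ozonide of 4 (1,2,4-trioxolane across C4 and C9; new centres undefined) | CC1=C(Cl)[C@@H]2OC(C)(C)O[C@@H]2C2OOC1O2 | intermediate (not isolated)
6 | (E)-3-chloro-3-[cis-5-(hydroxymethyl)-2,2-dimethyl-1,3-dioxolan-4-yl]-2-methylprop-2-en-1-ol (C7, C8 as in 4) | OC/C(C)=C(/Cl)[C@@H]1OC(C)(C)O[C@@H]1CO | intermediate
7 | [cis-5-[(E)-1,3-dichloro-2-methylprop-1-enyl]-2,2-dimethyl-1,3-dioxolan-4-yl]methanol | ClC/C(C)=C(/Cl)[C@@H]1OC(C)(C)O[C@@H]1CO | intermediate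
8 | cis-5-[(E)-1,3-dichloro-2-methylprop-1-enyl]-2,2-dimethyl-1,3-dioxolane-4-carbaldehyde | ClC/C(C)=C(/Cl)[C@@H]1OC(C)(C)O[C@@H]1C=O | intermediate (not isolated)
9 | trans-5-[(E)-1,3-dichloro-2-methylprop-1-enyl]-2,2-dimethyl-1,3-dioxolane-4-carbaldehyde (C8 epimer of 8) | ClC/C(C)=C(/Cl)[C@@H]1OC(C)(C)O[C@H]1C=O | intermediate
10 | 1-[trans-5-[(E)-1,3-dichloro-2-methylprop-1-enyl]-2,2-dimethyl-1,3-dioxolan-4-yl]prop-2-en-1-ol, C9 S (8,9-anti) | ClC/C(C)=C(/Cl)[C@@H]1OC(C)(C)O[C@H]1[C@@H](O)C=C | intermediate
11 | acetoacetate (3-oxobutanoate) ester of 10 | ClC/C(C)=C(/Cl)[C@@H]1OC(C)(C)O[C@H]1[C@@H](OC(=O)CC(C)=O)C=C | intermediate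
12 | ozonide of the vinyl group of 11 (new centre undefined) | ClC/C(C)=C(/Cl)[C@@H]1OC(C)(C)O[C@H]1[C@@H](OC(=O)CC(C)=O)C1OOCO1 | intermediate (not isolated)
13 | C10 aldehyde bearing the C9 acetoacetate | ClC/C(C)=C(/Cl)[C@@H]1OC(C)(C)O[C@H]1[C@@H](OC(=O)CC(C)=O)C=O | intermediate (not isolated)
14 | 3-acetyl-5-[trans-5-[(E)-1,3-dichloro-2-methylprop-1-enyl]-2,2-dimethyl-1,3-dioxolan-4-yl]furan-2(5H)-one (C9 as in 10) | ClC/C(C)=C(/Cl)[C@@H]1OC(C)(C)O[C@H]1[C@H]1OC(=O)C(C(C)=O)=C1 | intermediate
15 | (E)-4-methoxybut-3-en-2-one | CO/C=C/C(C)=O | starting material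
16 | (E)-1-methoxypent-1-en-3-one | CO/C=C/C(=O)CC | intermediate
17 | (1E,3Z)-3-(tert-butyldimethylsilyloxy)-1-methoxypenta-1,3-diene | CO/C=C/C(O[Si](C)(C)C(C)(C)C)=C/C | intermediate
18 | Diels–Alder adduct: lactone cis-fused to ring A at C1–C10; C1 bears acetyl; C11 methyl and C14 methoxy cis to the lactone; C12 silyl enol ether | ClC/C(C)=C(/Cl)[C@@H]1OC(C)(C)O[C@H]1[C@H]2OC(=O)[C@@]3(C(C)=O)[C@@H]2[C@@H](C)C(O[Si](C)(C)C(C)(C)C)=C[C@H]3OC | intermediate
19 | macrocyclic C2 ketone with C1–C15(=O)–O–C9 lactone bridge (ten-membered ring closed) | O=C1CC/C(C)=C(/Cl)[C@@H]2OC(C)(C)O[C@H]2[C@H]2OC(=O)[C@]13[C@@H]2[C@@H](C)C(O[Si](C)(C)C(C)(C)C)=C[C@H]3OC | intermediate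
20 | (2S)-alcohol from 19 | O[C@H]1CC/C(C)=C(/Cl)[C@@H]2OC(C)(C)O[C@H]2[C@H]2OC(=O)[C@]13[C@@H]2[C@@H](C)C(O[Si](C)(C)C(C)(C)C)=C[C@H]3OC | intermediate
21 | lactol from 20 (C15 hemiacetal, anomers) | O[C@H]1CC/C(C)=C(/Cl)[C@@H]2OC(C)(C)O[C@H]2[C@H]2OC(O)[C@]13[C@@H]2[C@@H](C)C(O[Si](C)(C)C(C)(C)C)=C[C@H]3OC | intermediate
22 | C2 acetate with C15 lactol acetate | CC(=O)O[C@H]1CC/C(C)=C(/Cl)[C@@H]2OC(C)(C)O[C@H]2[C@H]2OC(OC(C)=O)[C@]13[C@@H]2[C@@H](C)C(O[Si](C)(C)C(C)(C)C)=C[C@H]3OC | intermediate
23 | C15 tosylhydrazone with free C9 hydroxyl | CC(=O)O[C@H]1CC/C(C)=C(/Cl)[C@@H]2OC(C)(C)O[C@H]2[C@@H](O)[C@H]2[C@@H](C)C(O[Si](C)(C)C(C)(C)C)=C[C@@H](OC)[C@@]21/C=N/NS(=O)(=O)c1ccc(C)cc1 | intermediate (not isolated)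
24 | bicyclic C2 acetate with C15 methyl, free C9 hydroxyl, 7,8-acetonide, masked ring A enone | CC(=O)O[C@H]1CC/C(C)=C(/Cl)[C@@H]2OC(C)(C)O[C@H]2[C@@H](O)[C@H]2[C@@H](C)C(O[Si](C)(C)C(C)(C)C)=C[C@@H](OC)[C@@]21C | intermediate
25 | C9 tert-butyldimethylsilyl ether of 24 | CC(=O)O[C@H]1CC/C(C)=C(/Cl)[C@@H]2OC(C)(C)O[C@H]2[C@@H](O[Si](C)(C)C(C)(C)C)[C@H]2[C@@H](C)C(O[Si](C)(C)C(C)(C)C)=C[C@@H](OC)[C@@]21C | intermediate
26 | C12 ketone with C14 methoxy group | CC(=O)O[C@H]1CC/C(C)=C(/Cl)[C@@H]2OC(C)(C)O[C@H]2[C@@H](O[Si](C)(C)C(C)(C)C)[C@H]2[C@@H](C)C(=O)C[C@@H](OC)[C@@]21C | intermediate (not isolated)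
27 | ring A enone (C12 ketone, C13=C14) | CC(=O)O[C@H]1CC/C(C)=C(/Cl)[C@@H]2OC(C)(C)O[C@H]2[C@@H](O[Si](C)(C)C(C)(C)C)[C@H]2[C@@H](C)C(=O)C=C[C@@]21C | intermediate
28 | 12β-alcohol (cis to the C11 methyl) | CC(=O)O[C@H]1CC/C(C)=C(/Cl)[C@@H]2OC(C)(C)O[C@H]2[C@@H](O[Si](C)(C)C(C)(C)C)[C@H]2[C@@H](C)[C@@H](O)C=C[C@@]21C | intermediate
29 | 2,12-diacetate with 12α-acetate, 7,8-acetonide, 9-O-silyl ether | CC(=O)O[C@H]1CC/C(C)=C(/Cl)[C@@H]2OC(C)(C)O[C@H]2[C@@H](O[Si](C)(C)C(C)(C)C)[C@H]2[C@@H](C)[C@H](OC(C)=O)C=C[C@@]21C | intermediate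
30 | 7,8-diol (threo) of 29 | CC(=O)O[C@H]1CC/C(C)=C(/Cl)[C@H](O)[C@@H](O)[C@@H](O[Si](C)(C)C(C)(C)C)[C@H]2[C@@H](C)[C@H](OC(C)=O)C=C[C@@]21C | intermediate
31 | O7 2-bromopropanoate of 30 (bromide epimers) | CC(=O)O[C@H]1CC/C(C)=C(/Cl)[C@H](OC(=O)C(C)Br)[C@@H](O)[C@@H](O[Si](C)(C)C(C)(C)C)[C@H]2[C@@H](C)[C@H](OC(C)=O)C=C[C@@]21C | intermediate
32 | C8 ketone of 31 | CC(=O)O[C@H]1CC/C(C)=C(/Cl)[C@H](OC(=O)C(C)Br)C(=O)[C@@H](O[Si](C)(C)C(C)(C)C)[C@H]2[C@@H](C)[C@H](OC(C)=O)C=C[C@@]21C | intermediate
33 | 9-O-tert-butyldimethylsilyl ether of the target | CC(=O)O[C@H]1CC/C(C)=C(/Cl)[C@@H]2OC(=O)[C@H](C)[C@@]2(O)[C@@H](O[Si](C)(C)C(C)(C)C)[C@H]2[C@@H](C)[C@H](OC(C)=O)C=C[C@@]21C | intermediate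
34 | CNP0296164.1 (1S,2S,7R,8R,9S,10S,11R,12R,17R) | CC(=O)O[C@H]1CC/C(C)=C(/Cl)[C@@H]2OC(=O)[C@H](C)[C@@]2(O)[C@@H](O)[C@H]2[C@@H](C)[C@H](OC(C)=O)C=C[C@@]21C | target

Total step count: 26. Longest linear sequence: 24 steps (steps 1–9 and 12–26, from 1 to 34); diene 17 takes 2 steps (10 and 11).

Steps most likely to fail

Step 1. The enzyme may hydroxylate the benzylic methyl group, or bind the arene with chlorine and not iodine as anchor, so that little diol or the wrong enantiomer is formed. The fallback removes the benzylic position: in place of 1 (no numbered compound precedes the key step) it sets out from commercial 2-bromo-1-chloro-4-iodobenzene F1, which is fed to a polyhalobenzene-accepting Rieske dioxygenase and should give, at the same unsubstituted edge, cis-4-bromo-3-chloro-6-iodocyclohexa-3,5-diene-1,2-diol F2. Acetonide formation (2,2-dimethoxypropane, TsOH) gives 5-bromo-4-chloro-7-iodo-2,2-dimethyl-3a,7a-dihydro-1,3-benzodioxole F3. Selective hydrodeiodination (Pd(PPh3)4, Bu3SnH) gives 5-bromo-4-chloro-2,2-dimethyl-3a,7a-dihydro-1,3-benzodioxole F4. Negishi methylation at the C–Br bond (MeZnCl, Pd(PPh3)4, THF) then gives 4, where the route resumes.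

Step 13. Intermolecular alkylation, O-alkylation or base-induced decomposition of the hard potassium enolate may outrun ten-membered ring closure. The fallback uses a soft, doubly stabilised carbanion and sets out from 10. Acylation with the acyl Meldrum's acid 5-[1-hydroxy-2-(phenylsulfonyl)ethylidene]-2,2-dimethyl-1,3-dioxane-4,6-dione F5 (made from (phenylsulfonyl)acetic acid, Meldrum's acid, DCC and DMAP; toluene, 80 °C) gives the 3-oxo-4-(phenylsulfonyl)butanoate ester of 10 F6. Ozonolysis and Knoevenagel closure as in step 9 give the 3-[(phenylsulfonyl)acetyl]butenolide F7. Cycloaddition with 17 as in step 12 gives the sulfonyl cycloadduct F8. Ring closure at C3–C4 (Cs2CO3, NaI, MeCN, high dilution) gives the macrocyclic β-keto sulfone F9, and reductive desulfonylation (SmI2, THF/MeOH, −78 °C) gives 19, where the route resumes.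

Step 9. Amine catalysis may epimerise C9 through the enol of aldehyde 13 or the furanolate of 14. The fallback builds the butenolide by metathesis and reveals the acetyl group by a neutral oxidation; it sets out from 10. Commercial methyl 3-hydroxy-2-methylenebutanoate is silylated (Et3SiCl, imidazole) to methyl 2-methylene-3-(triethylsilyloxy)butanoate F10 and saponified (LiOH) to 2-methylene-3-(triethylsilyloxy)butanoic acid F11. Esterification of 10 (DCC, DMAP) gives the 2-substituted acrylate ester F12. Ring-closing metathesis (second-generation Hoveyda–Grubbs catalyst, toluene, 80 °C) gives the 3-[1-(triethylsilyloxy)ethyl]butenolide F13. HF·pyridine gives the 3-(1-hydroxyethyl)butenolide F14, and Dess–Martin oxidation gives 14, where the route resumes; the carbinol centre of the side chain is erased in that oxidation, so either epimer serves.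

Further compounds
F1 | step 1 | 2-bromo-1-chloro-4-iodobenzene | Clc1ccc(I)cc1Br
F2 | step 1 | cis-4-bromo-3-chloro-6-iodocyclohexa-3,5-diene-1,2-diol (configuration as in 2) | BrC1=C(Cl)[C@H](O)[C@H](O)C(I)=C1
F3 | step 1 | 5-bromo-4-chloro-7-iodo-2,2-dimethyl-3a,7a-dihydro-1,3-benzodioxole | BrC1=C(Cl)[C@@H]2OC(C)(C)O[C@@H]2C(I)=C1
F4 | step 1 | 5-bromo-4-chloro-2,2-dimethyl-3a,7a-dihydro-1,3-benzodioxole | BrC1=C(Cl)[C@@H]2OC(C)(C)O[C@@H]2C=C1
F5 | step 13 | 5-[1-hydroxy-2-(phenylsulfonyl)ethylidene]-2,2-dimethyl-1,3-dioxane-4,6-dione | CC1(C)OC(=O)C(=C(O)CS(=O)(=O)c2ccccc2)C(=O)O1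
F6 | step 13 | 3-oxo-4-(phenylsulfonyl)butanoate ester of 10 | ClC/C(C)=C(/Cl)[C@@H]1OC(C)(C)O[C@H]1[C@@H](OC(=O)CC(=O)CS(=O)(=O)c1ccccc1)C=C
F7 | step 13 | 3-[(phenylsulfonyl)acetyl]butenolide analogue of 14 | ClC/C(C)=C(/Cl)[C@@H]1OC(C)(C)O[C@H]1[C@H]1OC(=O)C(C(=O)CS(=O)(=O)c2ccccc2)=C1
F8 | step 13 | sulfonyl analogue of cycloadduct 18 | ClC/C(C)=C(/Cl)[C@@H]1OC(C)(C)O[C@H]1[C@H]2OC(=O)[C@@]3(C(=O)CS(=O)(=O)c4ccccc4)[C@@H]2[C@@H](C)C(O[Si](C)(C)C(C)(C)C)=C[C@H]3OC
F9 | step 13 | 3-(phenylsulfonyl) derivative of macrocycle 19 (C3 undefined) | O=C1C(S(=O)(=O)c4ccccc4)C/C(C)=C(/Cl)[C@@H]2OC(C)(C)O[C@H]2[C@H]2OC(=O)[C@]13[C@@H]2[C@@H](C)C(O[Si](C)(C)C(C)(C)C)=C[C@H]3OC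
F10 | step 9 | methyl 2-methylene-3-(triethylsilyloxy)butanoate | C=C(C(C)O[Si](CC)(CC)CC)C(=O)OC
F11 | step 9 | 2-methylene-3-(triethylsilyloxy)butanoic acid | C=C(C(C)O[Si](CC)(CC)CC)C(=O)O
F12 | step 9 | 2-methylene-3-(triethylsilyloxy)butanoate ester of 10 | ClC/C(C)=C(/Cl)[C@@H]1OC(C)(C)O[C@H]1[C@@H](OC(=O)C(=C)C(C)O[Si](CC)(CC)CC)C=C
F13 | step 9 | 3-[1-(triethylsilyloxy)ethyl]butenolide analogue of 14 | ClC/C(C)=C(/Cl)[C@@H]1OC(C)(C)O[C@H]1[C@H]1OC(=O)C(C(C)O[Si](CC)(CC)CC)=C1
F14 | step 9 | 3-(1-hydroxyethyl)butenolide analogue of 14 | ClC/C(C)=C(/Cl)[C@@H]1OC(C)(C)O[C@H]1[C@H]1OC(=O)C(C(C)O)=C1
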